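The numbers in the tables are calculated for an exercise; the scatter is artificial.

It is easy to read a slow feed by its whole charge, though a reacting molecule meets what stands in the flask at its own moment.

the same everywhere: starting material 11 mM
- north-east: first nucleophile 22 mM; second nucleophile 22 mM; run made earlier
- south-east: first nucleophile 11 mM; second nucleophile 22 mM; run made earlier
- south: first nucleophile 44 mM; second nucleophile 22 mM; run made earlier
- Tuesday's: first nucleophile 22.0 mM; second nucleophile 22.0 mM (in portions, 5, over 50 h); first portion at the start, last at 50 h; time 2.5 d
- Wednesday's: first nucleophile 22.0 mM; second nucleophile 22.0 mM (fed, over 50 h); all else is in the flask from the start; the feed brings no volume worth counting; time 2.5 d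
- Thursday's: first nucleophile 22.0 mM; second nucleophile 22.0 mM; everything together at the start; time 2.5 d
- Saturday's: first nucleophile 22.0 mM (fed, over 50 h); second nucleophile 22.0 mM; all else is in the flask from the start; the feed brings no volume worth counting; time 2.5 d

north-east run (percent of the starting material charged)

| time / d | target / % | starting material / % |
|---|---|---|
| 0.333 | 18.8 | 40.2 |
| 0.833 | 29.2 | 10.8 |
| 1.67 | 25.4 | 0 |
| 2.50 | 22.4 | 0 |

south-east run (percent of the starting material charged)

| time / h | target / % | starting material / % |
|---|---|---|
| 4.00 | 7.7 | 66.1 |
| 8.00 | 10.3 | 41.5 |
| 20.0 | 16.4 | 11.2 |
| 50.0 | 12.9 | 0 |

south run (percent of the starting material charged)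

| time / h | target / % | starting material / % |
|---|---|---|
| 6.00 | 25.1 | 51.5 |
| 15.0 | 39.0 | 18.1 |
| 30.0 | 42.4 | 4.7 |
| 50.0 | 35.8 | 0 |

(standard deviation of a reading: 1 percentage point)

- what was read earlier has a scatter of 1 percentage point, one standard deviation
- a reading or a percentage of target counts all its forms, free or not

- which flask leads in amount of target, in percent of the starting material charged ("all alike" within 1.5 percentage points) (Tuesday's / Wednesday's / Thursday's / Saturday's / all alike)
- how much target is there at the end, in percent of the starting material charged: Tuesday's
- how much target is there at the end, in percent of the starting material charged: Wednesday's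
- how much target is there at the end, in percent of the starting material charged: Thursday's
- how much target is there at the end, in percent of the starting material charged: Saturday's

Start with the starting material. In the south run it stands at 51.5% after 6.00 h, a first-order rate constant of 0.111 h⁻¹. The south-east run, with a quarter of that first nucleophile, reads 0.104 h⁻¹. So the first nucleophile is not in this rate-limiting step: the starting material turns by itself into an intermediate, and something competes for that afterwards.

The share reaching target does rise with the first nucleophile. Take the competitor to be the second nucleophile, an assumption, since its charge was never varied. Then target over the rest of what was consumed equals a selectivity factor times [first nucleophile]/[second nucleophile]. The same south reading gives 0.536.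

Now count turnovers: the feed turnover number, the rate constant times the feed time, is how many lifetimes of the starting material fit into the feed, here 5.53. An average molecule reacts one lifetime in, when a steady feed has delivered the charge divided by that number, 3.98 mM; take this as the level it meets, ignoring what capture consumes.

Wednesday's then sends 74.8% the target's way, Thursday's 34.9%, and Saturday's, with the first nucleophile at that level, 8.84%. Tuesday's first portion, 4.40 mM, stands from the start, more than 3.98 mM, so you expect Wednesday's to lead. These shares estimate what is made, not what stands at the end, and target fades: the north-east run reads 29.2% at 0.833 d and 22.4% at 2.50 d.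

The forecast names Wednesday's, with 47% for Tuesday's, 51% for Wednesday's, 22.5% for Thursday's and 8% for Saturday's, adding “so the ranges are wide”.

    starting material → intermediate (k = 0.110 h⁻¹)
    first nucleophile + intermediate → target (k = 150 L mol⁻¹ h⁻¹)
    second nucleophile + intermediate → other capture product (k = 290 L mol⁻¹ h⁻¹)
    target → over-reaction product (k = 0.120 h⁻¹)
    second nucleophile + target ⇌ idle adduct, settled at all times (K = 700 L mol⁻¹)

The flasks give 24.6% on Tuesday's, 26.6% on Wednesday's, 21.3% on Thursday's and 6.40% on Saturday's, so Wednesday's leads. Wednesday's ends with 56.9% of over-reaction product, more than its target. Your 5.53 turnovers left 25.2% for other capture product; Wednesday's holds 16.4%, less than that.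

On the neighbour of Wednesday's with 5.5 mM of first nucleophile, the turnovers stay 5.53, so the level met stays 3.98 mM, and other capture product should take 57.4%. The computed flask holds 54.1% of it, with 9.87% of target.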